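**Remark on the chemistry:** the target is (2S)-5,7-dimethoxy-2-(3,4,5-trimethoxyphenyl)chroman-4-one. At C2 the CIP order is O > aryl > CH2 > H in hydroxy ester 10, lactone 12 and the target, so retention keeps the descriptor (S) throughout.

## Retrosynthetic overview

1. Ring C (O1–C2–C3–C4–C4a–C8a) is cut at O1–C8a and C4–C4a. C8a and C4a become the two sp carbons of 3,5-dimethoxybenzyne, and O1–C2–C3–C4 closes on itself through the O1–C4 acyl bond as (S)-4-(3,4,5-trimethoxyphenyl)oxetan-2-one.
2. Forward, the aryne inserts into the O1–C4 bond of the β-lactone, so ring C grows from four to six atoms and both bonds to ring A form in one operation.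
3. Enabling feature: on ring A the acyl carbon C4a lies between C8a (bearing O1) and C5 (bearing OMe). This 1-O/2-acyl/3-OMe pattern is what a 3-methoxyaryne gives with an O-nucleophile/acyl-electrophile pair. The only stereocentre, C2, is bonded to O1 and C3 and lies outside every bond made or broken.
4. Ring order: rings A and B are bought. The oxetanone is closed first (β-keto ester → asymmetric transfer hydrogenation → saponification → lactonisation). Ring C is formed last by the 4→6 expansion. The aryne precursor comes from 3,5-dimethoxyphenol by carbamate-directed ortho-silylation.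

Key step: step 7

## Route

**Step 1**
Reactants: 1 3,5-dimethoxyphenol
Product: 2 3,5-dimethoxyphenyl N-isopropylcarbamate
Conditions: i-PrNCO, Et3N (cat.), CH2Cl2, rt
Reagents that add atoms: isopropyl isocyanate, CC(C)N=C=O
Why: base-catalysed addition of a phenol to an isocyanate (O-carbamoylation) installs a strong ortho-directing group that can later be removed under mild conditions.

**Step 2**
Reactants: 2 3,5-dimethoxyphenyl N-isopropylcarbamate
Product: 6 3,5-dimethoxy-2-(trimethylsilyl)phenyl N-isopropylcarbamate, via N-TBS carbamate 3 (not isolated), via ortho-lithiated N-TBS carbamate 4 (not isolated), via N-TBS C-TMS carbamate 5 (not isolated)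
Conditions: TBSOTf, TMEDA, Et2O, 0 °C to rt; n-BuLi, TMEDA, −78 °C; TMSCl, −78 °C to rt; aq. NaHSO4
Reagents that add atoms: chlorotrimethylsilane, C[Si](C)(C)Cl
Why: directed ortho-metalation of the N-silylated carbamate should occur at C2, the position flanked by the carbamate (the stronger director) and a methoxy group, rather than at C4 between the two methoxy groups; the aryllithium is silylated and the labile N–Si bond is hydrolysed on acidic work-up.

**Step 3**
Reactants: 6 3,5-dimethoxy-2-(trimethylsilyl)phenyl N-isopropylcarbamate
Product: 8 3,5-dimethoxy-2-(trimethylsilyl)phenyl trifluoromethanesulfonate, via silylphenol 7 (not isolated)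
Conditions: DBU, Et2NH, MeCN, 40 °C; then PhNTf2, rt
Reagents that add atoms: N-phenylbis(trifluoromethanesulfonimide), O=S(=O)(N(c1ccccc1)S(=O)(=O)C(F)(F)F)C(F)(F)F
Why: E1cB cleavage of the N–H carbamate (the isocyanate is trapped by Et2NH as a urea) frees the phenoxide, which is O-triflated in the same flask to give the o-silylaryl triflate aryne precursor.

**Step 4**
Reactants: 9 ethyl 3-oxo-3-(3,4,5-trimethoxyphenyl)propanoate
Product: 10 ethyl (S)-3-hydroxy-3-(3,4,5-trimethoxyphenyl)propanoate
Conditions: RuCl[(S,S)-TsDPEN](p-cymene) (1 mol%), HCO2H/Et3N (5:2), 40 °C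
Reagents that add atoms: none
Why: Noyori–Ikariya asymmetric transfer hydrogenation of an aryl ketone; in the six-membered outer-sphere transition state the CH/π contact between the η6-arene and the trimethoxyphenyl ring selects the ketone face, so the (S,S)-catalyst should give the (S)-carbinol as it does with acetophenone, leaving the ester untouched.

**Step 5**
Reactants: 10 ethyl (S)-3-hydroxy-3-(3,4,5-trimethoxyphenyl)propanoate
Product: 11 (S)-3-hydroxy-3-(3,4,5-trimethoxyphenyl)propanoic acid
Conditions: LiOH, THF/H2O (3:1), 0 °C; then 1 M HCl to pH 3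
Reagents that add atoms: lithium hydroxide, [Li+].[OH-]
Why: ester saponification at 0 °C, where the β-hydroxy carboxylate should neither dehydrate nor undergo retro-aldol cleavage; the carbinol centre is not involved.

**Step 6**
Reactants: 11 (S)-3-hydroxy-3-(3,4,5-trimethoxyphenyl)propanoic acid
Product: 12 (S)-4-(3,4,5-trimethoxyphenyl)oxetan-2-one
Conditions: PhSO2Cl, pyridine, 0–4 °C
Reagents that add atoms: none
Why: β-lactonisation by carboxyl activation; the mixed carboxylic–sulfonic anhydride is attacked by the β-hydroxyl at the acyl carbon (4-exo-trig), so the C–O bond at the stereocentre is never broken and the (S) configuration is retained.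

**Step 7**
Reactants: 12 (S)-4-(3,4,5-trimethoxyphenyl)oxetan-2-one; 8 3,5-dimethoxy-2-(trimethylsilyl)phenyl trifluoromethanesulfonate
Product: 15 (2S)-5,7-dimethoxy-2-(3,4,5-trimethoxyphenyl)chroman-4-one, via 3,5-dimethoxybenzyne 13 (not isolated), via ring-opened caesium alkoxide 14 (not isolated)
Conditions: CsF (3 equiv), 18-crown-6, CF3CH2ONa (15 mol%), THF, 0 °C to rt, slow addition of 8 (1.5 equiv); pH 7 buffer quench
Reagents that add atoms: none
Why: Proposed new method: formal insertion of aryne 13 into the acyl C–O bond of β-lactone 12, the oxygen counterpart of the known aryne insertions into the N–C(O) bond of β-lactams and amides, of the C–O addition of carboxylic acids to arynes and of the salicylate-to-xanthone annulation. Catalytic trifluoroethoxide opens the strained lactone at the acyl carbon (the normal site of attack for alkoxides) to alkoxide 14, which is the only strong nucleophile present when fluoride releases 13 from 8; 14 adds through oxygen to the aryne, and the aryl carbanion, in a medium without proton donors, closes the six-membered ring by 6-exo-trig attack on the activated ester and expels trifluoroethoxide, which carries the chain. No stereocentre is created: the O–C2 bond of the lactone is never broken, so the (S) centre of 12 should be carried into 15 with retention. The required regioselectivity (oxygen on the aryne carbon remote from OMe, acyl on the carbon next to OMe) is secured by the 3-methoxy group of 13, which through aryne distortion and inductive stabilisation of the ortho carbanion directs nucleophiles to the distal carbon, while the 5-methoxy group exerts only a weak effect. Chemoselectivity rests on the low stationary concentration of 13 (slow addition of 8), the absence of acidic C–H or O–H donors and the weakly basic relay, which should suppress enolisation of 12, proton transfer to the carbanion and base-induced opening of 15.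

## Compound list

1 | 3,5-dimethoxyphenol | COc1cc(O)cc(OC)c1 | starting material
2 | 3,5-dimethoxyphenyl N-isopropylcarbamate | COc1cc(OC)cc(OC(=O)NC(C)C)c1 | intermediate
3 | 3,5-dimethoxyphenyl N-(tert-butyldimethylsilyl)-N-isopropylcarbamate | COc1cc(OC)cc(OC(=O)N(C(C)C)[Si](C)(C)C(C)(C)C)c1 | intermediate
4 | 2-lithio-3,5-dimethoxyphenyl N-(tert-butyldimethylsilyl)-N-isopropylcarbamate | COc1cc(OC)c([Li])c(OC(=O)N(C(C)C)[Si](C)(C)C(C)(C)C)c1 | intermediate
5 | 3,5-dimethoxy-2-(trimethylsilyl)phenyl N-(tert-butyldimethylsilyl)-N-isopropylcarbamate | COc1cc(OC)c([Si](C)(C)C)c(OC(=O)N(C(C)C)[Si](C)(C)C(C)(C)C)c1 | intermediate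
6 | 3,5-dimethoxy-2-(trimethylsilyl)phenyl N-isopropylcarbamate | COc1cc(OC)c([Si](C)(C)C)c(OC(=O)NC(C)C)c1 | intermediate
7 | 3,5-dimethoxy-2-(trimethylsilyl)phenol (formed as its DBU-H+ phenoxide) | COc1cc(O)c([Si](C)(C)C)c(OC)c1 | intermediate
8 | 3,5-dimethoxy-2-(trimethylsilyl)phenyl trifluoromethanesulfonate | COc1cc(OC)c([Si](C)(C)C)c(OS(=O)(=O)C(F)(F)F)c1 | intermediate
9 | ethyl 3-oxo-3-(3,4,5-trimethoxyphenyl)propanoate | CCOC(=O)CC(=O)c1cc(OC)c(OC)c(OC)c1 | starting material
10 | ethyl (S)-3-hydroxy-3-(3,4,5-trimethoxyphenyl)propanoate | CCOC(=O)C[C@H](O)c1cc(OC)c(OC)c(OC)c1 | intermediate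
11 | (S)-3-hydroxy-3-(3,4,5-trimethoxyphenyl)propanoic acid | OC(=O)C[C@H](O)c1cc(OC)c(OC)c(OC)c1 | intermediate
12 | (S)-4-(3,4,5-trimethoxyphenyl)oxetan-2-one | O=C1C[C@@H](c2cc(OC)c(OC)c(OC)c2)O1 | intermediate
13 | 3,5-dimethoxybenzyne (1,2-didehydro-3,5-dimethoxybenzene) | COC1=CC(OC)=CC#C1 | intermediate
14 | caesium alkoxide of 2,2,2-trifluoroethyl (S)-3-hydroxy-3-(3,4,5-trimethoxyphenyl)propanoate | [Cs+].[O-][C@@H](CC(=O)OCC(F)(F)F)c1cc(OC)c(OC)c(OC)c1 | intermediate
15 | (2S)-5,7-dimethoxy-2-(3,4,5-trimethoxyphenyl)chroman-4-one | COc1cc(OC)c2c(c1)O[C@H](c1cc(OC)c(OC)c(OC)c1)CC2=O | target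

## Step count and risks

Total step count: 7. Longest linear sequence: 4 steps (steps 4, 5, 6, 7, or equally steps 1, 2, 3, 7).

**Steps most likely to fail**

**Step 7 (proposed new method).** Three processes may defeat it.
- The acyl relay may not keep pace with aryne release, so that the aryne is consumed by fluoride or by itself.
- The aryl carbanion may be quenched by proton transfer from the C3 methylene, followed by β-elimination to a cinnamate.
- Enantiopurity may erode, either by reversible base-induced (E1cB) opening of the product or by direct attack of the lactone carbonyl oxygen on the aryne followed by ionisation at the benzylic carbon.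

Fallback with known chemistry, setting out from keto ester 9 and returning at 15: transfer hydrogenation of 9 with the (R,R)-catalyst should give ethyl (R)-3-hydroxy-3-(3,4,5-trimethoxyphenyl)propanoate F1. Mitsunobu etherification of this alcohol with phenol 1 (PPh3, DIAD, toluene, 0 °C) should give, with inversion, ethyl (S)-3-(3,5-dimethoxyphenoxy)-3-(3,4,5-trimethoxyphenyl)propanoate F2. Saponification with LiOH gives (S)-3-(3,5-dimethoxyphenoxy)-3-(3,4,5-trimethoxyphenyl)propanoic acid F3, and oxalyl chloride with catalytic DMF gives (S)-3-(3,5-dimethoxyphenoxy)-3-(3,4,5-trimethoxyphenyl)propanoyl chloride F4. Intramolecular Friedel–Crafts acylation (SnCl4, CH2Cl2, −78 °C) at either of the two equivalent positions ortho to the ether oxygen closes ring C to 15.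

**Step 6.** Carboxyl activation may be diverted into dehydration or decarboxylative elimination, and the β-aryl-β-lactone may ionise at the benzylic C–O bond under the acidic pyridinium conditions or on silica.

Fallback, setting out from hydroxy ester 10 and returning at 12: Me2AlSPh (from Me3Al and PhSH, CH2Cl2, 0 °C) should convert 10 into S-phenyl (S)-3-hydroxy-3-(3,4,5-trimethoxyphenyl)propanethioate F5. Deprotonation of its hydroxyl with LiHMDS in THF at −78 °C and warming to 0 °C closes the lactone by 4-exo-trig attack of the alkoxide on the thioester with loss of thiophenoxide. This reaches 12 with retention under non-acidic conditions.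

**Step 2.** Metalation may occur at the wrong site (C4, between the two methoxy groups), or silylation of the crowded C2 position may be incomplete.

Fallback, setting out from phenol 1 and returning at 7 and 8: bromination with NBS (CH2Cl2, −78 °C) and separation from the 4-bromo isomer gives 2-bromo-3,5-dimethoxyphenol F6, in which the halogen fixes the position. O-silylation with HMDS gives (2-bromo-3,5-dimethoxyphenoxy)trimethylsilane F7. Bromine–lithium exchange with n-BuLi (THF, −78 °C) triggers the 1,3 O→C silyl shift (retro-Brook rearrangement) to the lithium salt of silylphenol 7, which is triflated in the same flask with Tf2O to 8.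

## Further compounds

F1 | step 7 | ethyl (R)-3-hydroxy-3-(3,4,5-trimethoxyphenyl)propanoate | CCOC(=O)C[C@@H](O)c1cc(OC)c(OC)c(OC)c1
F2 | step 7 | ethyl (S)-3-(3,5-dimethoxyphenoxy)-3-(3,4,5-trimethoxyphenyl)propanoate | CCOC(=O)C[C@H](Oc1cc(OC)cc(OC)c1)c1cc(OC)c(OC)c(OC)c1
F3 | step 7 | (S)-3-(3,5-dimethoxyphenoxy)-3-(3,4,5-trimethoxyphenyl)propanoic acid | OC(=O)C[C@H](Oc1cc(OC)cc(OC)c1)c1cc(OC)c(OC)c(OC)c1
F4 | step 7 | (S)-3-(3,5-dimethoxyphenoxy)-3-(3,4,5-trimethoxyphenyl)propanoyl chloride | ClC(=O)C[C@H](Oc1cc(OC)cc(OC)c1)c1cc(OC)c(OC)c(OC)c1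
F5 | step 6 | S-phenyl (S)-3-hydroxy-3-(3,4,5-trimethoxyphenyl)propanethioate | O=C(C[C@H](O)c1cc(OC)c(OC)c(OC)c1)Sc1ccccc1
F6 | step 2 | 2-bromo-3,5-dimethoxyphenol | COc1cc(O)c(Br)c(OC)c1
F7 | step 2 | (2-bromo-3,5-dimethoxyphenoxy)trimethylsilane | COc1cc(O[Si](C)(C)C)c(Br)c(OC)c1
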